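The readings are calculated with made-up constants; noise was put on by code.

common to all: gas 180 mM (held)
- north-east: solid substrate 1.5 M; the very flask that is asked about, followed so far
- north-west: solid substrate 3 M; run made earlier
- flask: solid substrate 1.5 M; time 12 min

| run | time / min | target / % |
|---|---|---|
| north-east | 0.250 | 0 |
| north-east | 0.667 | 0 |
| north-east | 1.33 | 1.9 |
| north-east | 2.00 | 4.1 |
| north-east | 3.00 | 6.1 |
| north-east | 4.00 | 7.2 |
| north-west | 0.333 | 1.0 |
| north-west | 1.00 | 0.5 |
| north-west | 1.50 | 1.1 |
| north-west | 2.50 | 1.1 |
| north-west | 4.00 | 3.6 |
| north-west | 5.00 | 4.2 |

(standard deviation of a reading: 0.5 percentage points)

- given per volume of solution although it is solid: solid substrate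
- at the start none of the solid substrate is in solution
- at the start none of the gas is in solution

- blue: doubling the saturation concentration of gas, all else as stated
- green: doubling the solubility of the solid substrate, all else as stated
- grey: doubling the dissolution coefficient of the solid substrate, all else as stated
- teal: doubling the transfer coefficient of the gas, all else as stated

* target at 12 min, in percent of the solid substrate charged
* the change that raises the amount of target at 12 min, in percent of the solid substrate charged most ("none" if none brings more than 2 percentage points) (blue / green / grey / teal / none)
* amount of target at 12 min, in percent of the solid substrate charged, after blue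

The last two north-east readings could not give me a slope: they differ by 1.1 percentage points, and a difference of two readings carries a scatter of 0.71 points. So I balanced the gas in solution, which is held at a saturation level of 180 mM and keeps being supplied, so it is no charge to set against 1.5 M of solid substrate. Gas enters solution at a coefficient times saturation minus its level and is then spent; once the two match (a steady state), target should grow steadily. The north-east chord from 1.33 min to 4.00 min gave 0.0298 M/min, which I call r, the steady making rate of target per volume. The north-west chord, with twice the charge, read 0.0278 M/min.

For the north-east flask at 12 min, r held from the start, ignoring the lag, gave an upper edge of 23.8 %, give or take 3.2 points from the scatter of the chord. My lower edge was the last reading, 7.2 %, give or take 0.5 points, since I expected no loss of target. Carrying r on from that reading, which already contains the lag, gave 23.1 %, my figure. I chose blue, which by my balance doubles r, and that put the upper edge at 47.6 %. The forecast went on “at a slightly declining” rate to 14 %, inside my edges but below my figure, with blue at 23 %.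

The north-east flask gave 23.6 %, and blue gave 42.9 %.

    solid substrate ⇌ dissolved substrate, rate k1*(cs1 - [dissolved substrate]) while solid is left; crystals form when [dissolved substrate] > cs1 (solubility = 1.10 M, k = 1.80 /min)
    dissolved substrate + coupling partner → target (k = 1.40 /M/min)
    coupling partner → side product (k = 2.80 /min)
    2 solid substrate → self-condensation product (k = 0.110 /M/min)
    2 solid substrate → homo dimer (k = 3.20 × 10⁻⁵ /M/min)
    gas ⇌ coupling partner, rate k6*(csat - [coupling partner]) (kL = 0.560 /min)

Coupling partner, the gas in solution, stood at 0.0218 M at 1.20 min and 0.0214 M at 12.0 min, when it was made 1.00 times as fast as it was used up. For the north-west charge left to 12 min, r gives 11.9 %, and that flask held 12.0 %.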